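A direct plan would join the two aromatic rings first and close ring C last: aldol addition of the lithium enolate of the prenylated arylacetate A2 to 2,4,6-tris(methoxymethoxy)benzaldehyde A1, oxidation and dealkoxycarbonylation to deoxybenzoin A3, aminomethylenation to enaminone A4, and ring closure with HCl in methanol, which would also remove the MOM groups. Its weakest steps would be:
- the aldol addition, alcohol oxidation and dealkoxycarbonylation: three operations and two discarded stereocentres for one ArCH2–C(=O)Ar bond;
- the making of the prenyl group of A2 by O-allylation, Claisen rearrangement, O-methylation and ruthenium-catalysed cross-metathesis: four steps for five carbons, after which the alkene must survive every later step;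
- the final acidic ring closure with threefold acetal cleavage, run on the most valuable material while the acid-sensitive prenyl alkene is present (addition of HCl or methanol, cyclisation onto the neighbouring methoxy group).

**Plan of the new route**
The retrosynthesis cuts the aryl–prenyl bond first (cross-coupling of an aryl bromide, last step) and then, in one operation, C4–C4a, O1–C8a and O1–C2.
The feature used: O1 and the C4 carbonyl sit on the neighbouring ring A carbons C8a and C4a, and the C5 oxygen lies beside C4a. A 3,5-bis(benzyloxy)benzyne therefore takes the carboxylate oxygen of a 2-aryl-3-methoxyacrylic acid at C8a and its acyl carbon at C4a, and the phenolate so formed closes ring C at C2.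
Ring order: ring B first carries the complete C2–C3–C4 chain; ring A enters last as the aryne and ring C forms in the same step.
C4 arrives as a carboxyl carbon, so no aldol/oxidation/decarboxylation and no stereocentre occur. The prenyl group is attached in one step, after the only acidic step.

Key step: step 7

Remark: 3,5-bis(benzyloxy)phenol (7) is taken as commercial; the alkene geometry of 5, 6 and 13 has no bearing on the product, and the target has no stereocentre.

**Step 1**
Reactants: 1 homovanillic acid [2-(4-hydroxy-3-methoxyphenyl)acetic acid]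
Product: 2 2-(3-bromo-4-hydroxy-5-methoxyphenyl)acetic acid
Conditions: Br2 (1.05 equiv), AcOH, 15 °C to rt, 2 h
Reagents that add atoms: bromine, BrBr
Why: Electrophilic aromatic bromination; the free phenol is the strongest activator and its only open ortho position should be attacked in preference to the positions activated by the methoxy group, as is the rule for 4-substituted guaiacols.

**Step 2**
Reactants: 2 2-(3-bromo-4-hydroxy-5-methoxyphenyl)acetic acid
Product: 3 methyl 2-(3-bromo-4,5-dimethoxyphenyl)acetate
Conditions: MeI (3 equiv), K2CO3 (3 equiv), DMF, rt to 40 °C, 12 h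
Reagents that add atoms: iodomethane, CI
Why: Twofold Williamson-type O-alkylation (phenoxide and carboxylate) by SN2 at iodomethane; K2CO3 is too weak to deprotonate the benzylic ester CH2, so no C-methylation is expected.

**Step 3**
Reactants: 3 methyl 2-(3-bromo-4,5-dimethoxyphenyl)acetate
Product: 5 methyl (E)-2-(3-bromo-4,5-dimethoxyphenyl)-3-methoxyacrylate, via sodium enolate 4 (not isolated)
Conditions: NaH (2.2 equiv), HCO2Me (5 equiv), DMF, 0 °C to rt, 4 h; then Me2SO4 (3 equiv), rt, 3 h
Reagents that add atoms: methyl formate, COC=O; dimethyl sulfate, COS(=O)(=O)OC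
Why: Crossed Claisen condensation of the ester enolate with non-enolisable methyl formate is driven by formation of the stabilised enolate 4, and the hard electrophile dimethyl sulfate should alkylate 4 at oxygen to give mainly the (E)-3-methoxyacrylate.

**Step 4**
Reactants: 5 methyl (E)-2-(3-bromo-4,5-dimethoxyphenyl)-3-methoxyacrylate
Product: 6 (E)-2-(3-bromo-4,5-dimethoxyphenyl)-3-methoxyacrylic acid
Conditions: LiOH·H2O (3 equiv), THF/MeOH/H2O, 45 °C, 6 h; then 1 M HCl to pH 3 at 0 °C
Reagents that add atoms: lithium hydroxide, [Li+].[OH-]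
Why: Saponification (acyl substitution by hydroxide) of the vinylogous carbonate ester; the enol ether is stable to base and should survive brief cold acidification.

**Step 5**
Reactants: 7 3,5-bis(benzyloxy)phenol
Product: 8 2-bromo-3,5-bis(benzyloxy)phenol
Conditions: NBS (1.0 equiv), CH2Cl2, −78 °C to −30 °C, 2 h
Reagents that add atoms: N-bromosuccinimide, O=C1CCC(=O)N1Br
Why: Electrophilic bromination ortho to the free hydroxyl group; the two ortho positions are equivalent by symmetry, the para position is shielded by two benzyloxy groups, and one equivalent of NBS in the cold should limit twofold bromination.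

**Step 6**
Reactants: 8 2-bromo-3,5-bis(benzyloxy)phenol
Product: 11 3,5-bis(benzyloxy)-2-(trimethylsilyl)phenyl trifluoromethanesulfonate, via aryl silyl ether 9 (not isolated), via lithium phenolate 10 (not isolated)
Conditions: HMDS (1.5 equiv), THF, 65 °C, 2 h, concentrate; n-BuLi (1.1 equiv), THF, −100 °C to −78 °C, 30 min; Tf2O (1.2 equiv), −100 °C to rt
Reagents that add atoms: hexamethyldisilazane, C[Si](C)(C)N[Si](C)(C)C; trifluoromethanesulfonic anhydride, O=S(=O)(OS(=O)(=O)C(F)(F)F)C(F)(F)F
Why: O-silylation, bromine–lithium exchange and 1,3-migration of silicon from oxygen to carbon (retro-Brook rearrangement) should give phenolate 10, which is triflated on oxygen; this is the standard way from an o-bromophenol to an o-silylaryl triflate, and the exchange is much faster than deprotonation of the benzyl ethers at −100 °C.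

**Step 7**
Reactants: 6 (E)-2-(3-bromo-4,5-dimethoxyphenyl)-3-methoxyacrylic acid; 11 3,5-bis(benzyloxy)-2-(trimethylsilyl)phenyl trifluoromethanesulfonate
Product: 14 5,7-bis(benzyloxy)-3-(3-bromo-4,5-dimethoxyphenyl)-4H-chromen-4-one, via aryne 12 (not isolated), via cesium acylphenolate 13 (not isolated)
Conditions: 11 (1.5 equiv), CsF (4 equiv), THF, 125 °C (sealed tube), 24 h
Reagents that add atoms: none
Why: Fluoride attacks silicon in 11 and loss of triflate gives aryne 12; the carboxylate of 6 adds through oxygen to the aryne carbon remote from the C5 benzyloxy group (future C8a), the aryl anion at future C4a attacks its own ester carbonyl through a four-membered transition state, and collapse of the benzoxetane alkoxide gives the o-acylphenolate 13, a net insertion of the aryne into the C–O bond of the acid. Phenolate 13 then closes ring C by 6-endo-trig conjugate addition to the β-methoxy enone and β-elimination of methoxide (oxa-Michael addition–elimination), the methoxide being protonated to methanol by the hydrogen fluoride that the acid set free. The closest known reaction type is the fluoride-induced insertion of arynes into the C–O bond of carboxylic acids to give o-hydroxyaryl ketones, which with α,β-unsaturated acids goes on in the same flask to 4-chromanones and with arylpropiolic acids to flavones. The regiochemistry is secured by the benzyloxy group beside the triple bond: its inductive pull distorts the aryne and stabilises negative charge on the adjacent carbon, so the nucleophile enters meta to it and the acyl group ends ortho to it, the pattern of a 5,7-dioxygenated chromone, while the second benzyloxy group is remote and does not compete. Attack of the aryl anion on the carbonyl carbon in preference to the β-carbon (which would lead to a coumarin) is expected because the s-cis aryl ester holds the anion next to the carbonyl group and the methoxy donor deactivates the β-position, and the high temperature favours acyl transfer over protonation of the anion. No stereocentre is formed and the alkene geometry of 6 is erased in the addition–elimination.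

**Step 8**
Reactants: 14 5,7-bis(benzyloxy)-3-(3-bromo-4,5-dimethoxyphenyl)-4H-chromen-4-one
Product: 15 3-(3-bromo-4,5-dimethoxyphenyl)-5,7-dihydroxy-4H-chromen-4-one
Conditions: BCl3 (1 M in CH2Cl2, 5 equiv), C6HMe5 (6 equiv), CH2Cl2, −78 °C to −30 °C, 1 h; MeOH quench, aqueous work-up
Reagents that add atoms: none
Why: Lewis acid cleavage of aryl benzyl ethers by BCl3 with pentamethylbenzene as a non-basic benzyl cation scavenger; the ring B methyl ethers and the aryl bromide should be untouched at low temperature, and no acid-sensitive alkene is present at this stage.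

**Step 9**
Reactants: 15 3-(3-bromo-4,5-dimethoxyphenyl)-5,7-dihydroxy-4H-chromen-4-one
Product: 16 piscerythrinetin [5,7-dihydroxy-3-[3,4-dimethoxy-5-(3-methylbut-2-en-1-yl)phenyl]-4H-chromen-4-one]
Conditions: tributyl(3-methylbut-2-en-1-yl)stannane (1.5 equiv), Pd(PPh3)4 (10 mol %), DMF (degassed), 100 °C, Ar, 6 h
Reagents that add atoms: tributyl(3-methylbut-2-en-1-yl)stannane, CCCC[Sn](CCCC)(CCCC)CC=C(C)C
Why: Stille coupling: oxidative addition of zerovalent palladium into the C–Br bond, transmetalation of the allylic stannane and reductive elimination at the unsubstituted terminus of the (1,1-dimethylallyl)palladium intermediate should give the linear prenyl arene, and the neutral conditions tolerate the free phenols and the base-sensitive ring C.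

**Compound list**
1 | homovanillic acid [2-(4-hydroxy-3-methoxyphenyl)acetic acid] | COc1cc(CC(=O)O)ccc1O | starting material
2 | 2-(3-bromo-4-hydroxy-5-methoxyphenyl)acetic acid | OC(=O)Cc1cc(Br)c(O)c(OC)c1 | intermediate
3 | methyl 2-(3-bromo-4,5-dimethoxyphenyl)acetate | COC(=O)Cc1cc(Br)c(OC)c(OC)c1 | intermediate
4 | sodium enolate of methyl 2-(3-bromo-4,5-dimethoxyphenyl)-3-oxopropanoate (not isolated) | [Na+].[O-]C=C(C(=O)OC)c1cc(Br)c(OC)c(OC)c1 | intermediate
5 | methyl (E)-2-(3-bromo-4,5-dimethoxyphenyl)-3-methoxyacrylate | CO/C=C(\c1cc(Br)c(OC)c(OC)c1)C(=O)OC | intermediate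
6 | (E)-2-(3-bromo-4,5-dimethoxyphenyl)-3-methoxyacrylic acid | CO/C=C(\c1cc(Br)c(OC)c(OC)c1)C(=O)O | intermediate
7 | 3,5-bis(benzyloxy)phenol | Oc1cc(OCc2ccccc2)cc(OCc2ccccc2)c1 | starting material
8 | 2-bromo-3,5-bis(benzyloxy)phenol | Oc1cc(OCc2ccccc2)cc(OCc2ccccc2)c1Br | intermediate
9 | [2-bromo-3,5-bis(benzyloxy)phenoxy]trimethylsilane (not isolated) | C[Si](C)(C)Oc1cc(OCc2ccccc2)cc(OCc2ccccc2)c1Br | intermediate
10 | lithium 3,5-bis(benzyloxy)-2-(trimethylsilyl)phenolate (not isolated) | [Li+].[O-]c1cc(OCc2ccccc2)cc(OCc2ccccc2)c1[Si](C)(C)C | intermediate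
11 | 3,5-bis(benzyloxy)-2-(trimethylsilyl)phenyl trifluoromethanesulfonate | C[Si](C)(C)c1c(OS(=O)(=O)C(F)(F)F)cc(OCc2ccccc2)cc1OCc1ccccc1 | intermediate
12 | 3,5-bis(benzyloxy)benzyne [3,5-bis(benzyloxy)-1,2-didehydrobenzene] (not isolated) | O(Cc1ccccc1)C1=CC(OCc2ccccc2)=CC#C1 | intermediate
13 | cesium 3,5-bis(benzyloxy)-2-[(E)-2-(3-bromo-4,5-dimethoxyphenyl)-3-methoxyacryloyl]phenolate (not isolated) | CO/C=C(\c1cc(Br)c(OC)c(OC)c1)C(=O)c1c([O-])cc(OCc2ccccc2)cc1OCc1ccccc1.[Cs+] | intermediate
14 | 5,7-bis(benzyloxy)-3-(3-bromo-4,5-dimethoxyphenyl)-4H-chromen-4-one | O=c1c(-c2cc(Br)c(OC)c(OC)c2)coc2cc(OCc3ccccc3)cc(OCc3ccccc3)c12 | intermediate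
15 | 3-(3-bromo-4,5-dimethoxyphenyl)-5,7-dihydroxy-4H-chromen-4-one | O=c1c(-c2cc(Br)c(OC)c(OC)c2)coc2cc(O)cc(O)c12 | intermediate
16 | piscerythrinetin [5,7-dihydroxy-3-[3,4-dimethoxy-5-(3-methylbut-2-en-1-yl)phenyl]-4H-chromen-4-one] | COc1cc(-c2coc3cc(O)cc(O)c3c2=O)cc(CC=C(C)C)c1OC | target

**Step count and risks**
Total: 9 steps. Longest linear sequence: 7 steps (steps 1–4, 7, 8, 9).

The three steps most likely to fail:

1. Step 7. The aryl anion may be protonated before the acyl shift (leaving an aryl ester), may attack the β-carbon instead of the carbonyl carbon, or the aryne may be consumed by the enol ether or by the phenolate. The fallback sets out from 7 and 6 and comes back at 14. Iodination of 7 ortho to the hydroxyl group (NIS, CH2Cl2, −78 °C) should give 3,5-bis(benzyloxy)-2-iodophenol F1. Esterification with 6 (EDC·HCl, DMAP, CH2Cl2) should give 3,5-bis(benzyloxy)-2-iodophenyl (E)-2-(3-bromo-4,5-dimethoxyphenyl)-3-methoxyacrylate F2. Iodine–magnesium exchange with i-PrMgCl·LiCl in THF at −40 °C (the ring B bromide should not exchange), followed by warming, should bring about the anionic Fries-type 1,3-shift of the acyl group from oxygen to carbon. This gives chloromagnesium 3,5-bis(benzyloxy)-2-[(E)-2-(3-bromo-4,5-dimethoxyphenyl)-3-methoxyacryloyl]phenolate F3, which should close to 14 in the flask or on mildly acidic work-up. Here the aryl anion is made on a preformed ester by halogen–metal exchange, with no aryne and no proton source.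

2. Step 9. The prenyl group may be transferred with allylic transposition, or oxidative addition at the electron-rich, ortho-substituted bromide may be slow and end in protodebromination. The fallback sets out from 15 and comes back at 16. Stille coupling with allyltributylstannane (Pd(PPh3)4, DMF, 100 °C) should give 3-(3-allyl-4,5-dimethoxyphenyl)-5,7-dihydroxy-4H-chromen-4-one F4, for which no regiochemical question arises. Olefin cross-metathesis with excess 2-methyl-2-butene (second-generation Grubbs catalyst RuCl2(=CHPh)(PCy3)(H2IMes), CH2Cl2, 40 °C) should then give 16.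

3. Step 5. Bromination may occur para to the hydroxyl group or twice on the very electron-rich ring. The fallback sets out from 7 and comes back at 11, bypassing 8. Carbamoylation with ClC(O)NEt2 (NaH, THF) should give 3,5-bis(benzyloxy)phenyl diethylcarbamate F5. Directed ortho-metalation with s-BuLi/TMEDA in THF at −78 °C (between carbamate and benzyloxy group; both such positions are equivalent) and quench with TMSCl should give 3,5-bis(benzyloxy)-2-(trimethylsilyl)phenyl diethylcarbamate F6. Reductive cleavage of the carbamate with LiAlH4 in THF should give 3,5-bis(benzyloxy)-2-(trimethylsilyl)phenol F7, and triflation (Tf2O, pyridine, CH2Cl2, 0 °C) should give 11.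

**Further compounds**
F1 | step 7 | 3,5-bis(benzyloxy)-2-iodophenol | Oc1cc(OCc2ccccc2)cc(OCc2ccccc2)c1I
F2 | step 7 | 3,5-bis(benzyloxy)-2-iodophenyl (E)-2-(3-bromo-4,5-dimethoxyphenyl)-3-methoxyacrylate | CO/C=C(\c1cc(Br)c(OC)c(OC)c1)C(=O)Oc1cc(OCc2ccccc2)cc(OCc2ccccc2)c1I
F3 | step 7 | chloromagnesium 3,5-bis(benzyloxy)-2-[(E)-2-(3-bromo-4,5-dimethoxyphenyl)-3-methoxyacryloyl]phenolate | CO/C=C(\c1cc(Br)c(OC)c(OC)c1)C(=O)c1c(O[Mg]Cl)cc(OCc2ccccc2)cc1OCc1ccccc1
F4 | step 9 | 3-(3-allyl-4,5-dimethoxyphenyl)-5,7-dihydroxy-4H-chromen-4-one | C=CCc1cc(-c2coc3cc(O)cc(O)c3c2=O)cc(OC)c1OC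
F5 | step 5 | 3,5-bis(benzyloxy)phenyl diethylcarbamate | CCN(CC)C(=O)Oc1cc(OCc2ccccc2)cc(OCc2ccccc2)c1
F6 | step 5 | 3,5-bis(benzyloxy)-2-(trimethylsilyl)phenyl diethylcarbamate | CCN(CC)C(=O)Oc1cc(OCc2ccccc2)cc(OCc2ccccc2)c1[Si](C)(C)C
F7 | step 5 | 3,5-bis(benzyloxy)-2-(trimethylsilyl)phenol | Oc1cc(OCc2ccccc2)cc(OCc2ccccc2)c1[Si](C)(C)C
A1 | direct plan | 2,4,6-tris(methoxymethoxy)benzaldehyde | O=Cc1c(OCOC)cc(OCOC)cc1OCOC
A2 | direct plan | methyl 2-[3,4-dimethoxy-5-(3-methylbut-2-en-1-yl)phenyl]acetate | COC(=O)Cc1cc(CC=C(C)C)c(OC)c(OC)c1
A3 | direct plan | 2-[3,4-dimethoxy-5-(3-methylbut-2-en-1-yl)phenyl]-1-[2,4,6-tris(methoxymethoxy)phenyl]ethan-1-one | O=C(Cc1cc(CC=C(C)C)c(OC)c(OC)c1)c1c(OCOC)cc(OCOC)cc1OCOC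
A4 | direct plan | (E)-3-(dimethylamino)-2-[3,4-dimethoxy-5-(3-methylbut-2-en-1-yl)phenyl]-1-[2,4,6-tris(methoxymethoxy)phenyl]prop-2-en-1-one | CN(C)/C=C(\c1cc(CC=C(C)C)c(OC)c(OC)c1)C(=O)c1c(OCOC)cc(OCOC)cc1OCOC
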